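**Plan**

- Retrosynthesis: the six O–CH3 bonds are cut first, then the C1–C2 bond of the 1,2-dihydronaphthalene, which opens the carbocycle to an acyclic (E)-2-benzylidene-1,4-diketone carrying an ortho 4-hydroxybenzhydrol; the C3=C4 alkene (Wittig), the C1–aryl and C4a–CHO bonds and the two aryl–C(O) bonds follow.
- Forward: Grignard addition, silylation and formylation give the aldehyde, a twofold Friedel–Crafts acylation gives the enedione, and a phosphine-mediated Wittig reaction joins the two; after desilylation the only new ring (C1–C2–C3–C4–C4a–C8a) closes, and demethylation ends the route.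
- Enabling feature: C1 carries a 4-hydroxyphenyl ring and is therefore the exocyclic carbon of a latent para-quinone methide, while C2 is the enolisable α-carbon of the C2 aroyl ketone, held by the (E)-C3=C4 alkene within reach of C1 for six-membered closure.
- Stereochemistry: C1 (R) is set by a chiral phosphoric acid that selects one face of the planar quinone methide, into which both enantiomers of the racemic carbinol converge; C2 (S) follows by enol-mediated equilibration to the trans isomer.

Key step: step 7

Assumption: the sense of induction of the binaphthyl phosphoric acid cannot be predicted with confidence; the acid is used as the enantiomer that proves to favour the (1R) series. TBS = tert-butyldimethylsilyl; racemic compounds are drawn without a stereodescriptor.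

**Route**

Step 1
Reactants: 1 2-bromo-4,5-dimethoxybenzaldehyde; 2 (4-bromophenoxy)(tert-butyl)dimethylsilane
Product: 4 (2-bromo-4,5-dimethoxyphenyl)(4-{[tert-butyl(dimethyl)silyl]oxy}phenyl)methanol (racemic), via arylmagnesium bromide 3 (not isolated)
Conditions: 2, Mg turnings, THF, 50 °C; then 1, THF, 0 °C; aq. NH4Cl
Reagents that add atoms: none
Why: Grignard addition of an arylmagnesium bromide to an aromatic aldehyde should be clean because the aryl silyl ether and the ring bromide of 1 are inert to the organomagnesium species at 0 °C; the carbinol centre forms as a racemate, which is acceptable because it is erased in step 7.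

Step 2
Reactants: 4 bromo benzhydrol
Product: 5 tert-butyl{(2-bromo-4,5-dimethoxyphenyl)(4-{[tert-butyl(dimethyl)silyl]oxy}phenyl)methoxy}dimethylsilane (racemic)
Conditions: TBSCl, imidazole, DMF, rt → 40 °C
Reagents that add atoms: tert-butyldimethylsilyl chloride, CC(C)(C)[Si](C)(C)Cl
Why: Imidazole-promoted silyl ether formation on a secondary alcohol masks the benzhydrol, so that the lithiation needs no second equivalent of base and the aldehyde made next cannot close to a lactol.

Step 3
Reactants: 5 bis-TBS bromide
Product: 7 2-[{[tert-butyl(dimethyl)silyl]oxy}(4-{[tert-butyl(dimethyl)silyl]oxy}phenyl)methyl]-4,5-dimethoxybenzaldehyde (racemic), via aryllithium 6 (not isolated)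
Conditions: n-BuLi, THF, −78 °C, short; then DMF, −78 → 0 °C; aq. NH4Cl
Reagents that add atoms: N,N-dimethylformamide, CN(C)C=O
Why: Bromine–lithium exchange and formylation of the aryllithium with DMF should outrun benzylic deprotonation at −78 °C, and the bulky silyl group with a short lithiation time should suppress oxygen-to-carbon silyl migration (retro-Brook rearrangement).

Step 4
Reactants: 8 fumaryl chloride; 9 1,3-dimethoxybenzene
Product: 10 (E)-1,4-bis(2,4-dimethoxyphenyl)but-2-ene-1,4-dione
Conditions: 9 (2.2 equiv in total), AlCl3 (2.4 equiv), CH2Cl2, 0 °C → rt; ice/aq. HCl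
Reagents that add atoms: 1,3-dimethoxybenzene (second equivalent of 9), COc1cccc(OC)c1
Why: Twofold Friedel–Crafts acylation, one molecule of 1,3-dimethoxybenzene at each acid chloride terminus, should occur at C4 of the arene (para to one methoxy group and ortho to the other), and the (E)-geometry of fumaryl chloride is carried into the enedione.

Step 5
Reactants: 7 bis-TBS aldehyde; 10 enedione
Product: 12 (E)-2-{2-[{[tert-butyl(dimethyl)silyl]oxy}(4-{[tert-butyl(dimethyl)silyl]oxy}phenyl)methyl]-4,5-dimethoxybenzylidene}-1,4-bis(2,4-dimethoxyphenyl)butane-1,4-dione (racemic), via phosphorus ylide 11 (not isolated)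
Conditions: 10 (1.2 equiv), PBu3 (1.2 equiv), THF, 0 °C → rt; then 7, 60 °C
Reagents that add atoms: none
Why: Conjugate addition of PBu3 to the enedione and proton shift give the acyl-stabilised ylide 11, which olefinates the aldehyde in a Wittig reaction; stabilised ylides place the aryl group trans to the acyl group, so the (E)-alkene with the arene cis to the CH2 arm should predominate, which is the geometry ring closure needs.

Step 6
Reactants: 12 bis-TBS benzylidene diketone
Product: 13 (E)-2-{2-[hydroxy(4-hydroxyphenyl)methyl]-4,5-dimethoxybenzylidene}-1,4-bis(2,4-dimethoxyphenyl)butane-1,4-dione (racemic)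
Conditions: Bu4NF/AcOH (1:1, 3 equiv), THF, 0 °C → rt
Reagents that add atoms: none
Why: Fluoride-mediated desilylation should cleave the aryl and the benzhydryl silyl ether, and the acetic acid buffer should prevent both alkoxide-driven oxa-Michael addition to the enone and acid-driven ionisation of the benzhydrol.

Step 7
Reactants: 13 racemic 4-hydroxybenzhydrol benzylidene diketone
Product: 16 [(1R,2S)-1-(4-hydroxyphenyl)-6,7-dimethoxy-1,2-dihydronaphthalene-2,3-diyl]bis[(2,4-dimethoxyphenyl)methanone], via para-quinone methide 14 (not isolated), via cis-(1R,2R) epimer 15 (not isolated)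
Conditions: 3,3'-bis(2,4,6-triisopropylphenyl)-1,1'-binaphthalene-2,2'-diyl hydrogen phosphate (10 mol%, the enantiomer that delivers 1R), 4 Å MS, PhMe (0.01 M), 0 °C → rt; then Et3N (0.3 equiv), rt
Reagents that add atoms: none
Why: Proposed new method: the phosphoric acid should dehydrate the 4-hydroxybenzhydrol to the para-quinone methide 14 and, as hydrogen-bond donor and acceptor, enolise the only enolisable ketone to a dienol whose α-carbon adds to the methide carbon in a 1,6-addition that forms C1–C2 and re-aromatises the phenol; the closest known reaction type is the chiral phosphoric acid-catalysed enantioselective 1,6-addition of enol-type carbon nucleophiles (1,3-dicarbonyl compounds, naphthols, indoles) to para-quinone methides generated in situ from 4-hydroxybenzyl alcohols, extended here to an intramolecular simple-ketone dienol. The carbocycle C1–C2–C3–C4–C4a–C8a closes in a 6-(enolexo)-exo-trig mode. C1 is set by the catalyst: the phosphate is hydrogen-bonded to the quinone methide oxygen and to the enol hydroxyl in a chiral ion pair, so one face of the planar methide is attacked and both enantiomers of 13 converge. C2 is set thermodynamically: it lies α to a ketone and epimerises through its enol (completed by the Et3N treatment), so any cis epimer 15 drains to the trans isomer, in which the C1 aryl and C2 aroyl groups are pseudo-axial and avoid the peri hydrogen at C8 and the C3 aroyl group. The step needs face selection at C1 and carbon- over oxygen-alkylation at a single site; the (E)-alkene holds the CH2 arm cis to the methide-bearing ring so that only this α-carbon reaches C1 through a six-membered transition state (the enol oxygen would close an eight-membered ring), and the C3 ketone has no α-hydrogen.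

Step 8
Reactants: 16 trans-(1R,2S) hexamethyl ether
Product: 17 [(1R,2S)-6,7-dihydroxy-1-(4-hydroxyphenyl)-1,2-dihydronaphthalene-2,3-diyl]bis[(2,4-dihydroxyphenyl)methanone] (CNP0195549.2)
Conditions: BBr3 (15 equiv), CH2Cl2, −78 °C → rt; H2O, 0 °C
Reagents that add atoms: none
Why: Lewis acid-mediated cleavage of aryl methyl ethers with BBr3, chelation-assisted for the two methoxy groups ortho to the carbonyls, should free all six phenols; C1 bears no acidic hydrogen and C2 already holds its preferred trans configuration, so neither stereocentre should be disturbed.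

**Compound list**

1 | 2-bromo-4,5-dimethoxybenzaldehyde | COc1cc(Br)c(C=O)cc1OC | starting material
2 | (4-bromophenoxy)(tert-butyl)dimethylsilane | CC(C)(C)[Si](C)(C)Oc1ccc(Br)cc1 | starting material
3 | (4-{[tert-butyl(dimethyl)silyl]oxy}phenyl)magnesium bromide | CC(C)(C)[Si](C)(C)Oc1ccc([Mg]Br)cc1 | intermediate (not isolated)
4 | (2-bromo-4,5-dimethoxyphenyl)(4-{[tert-butyl(dimethyl)silyl]oxy}phenyl)methanol, racemic | COc1cc(Br)c(C(O)c2ccc(O[Si](C)(C)C(C)(C)C)cc2)cc1OC | intermediate
5 | tert-butyl{(2-bromo-4,5-dimethoxyphenyl)(4-{[tert-butyl(dimethyl)silyl]oxy}phenyl)methoxy}dimethylsilane, racemic | COc1cc(Br)c(C(O[Si](C)(C)C(C)(C)C)c2ccc(O[Si](C)(C)C(C)(C)C)cc2)cc1OC | intermediate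
6 | {2-[{[tert-butyl(dimethyl)silyl]oxy}(4-{[tert-butyl(dimethyl)silyl]oxy}phenyl)methyl]-4,5-dimethoxyphenyl}lithium, racemic | [Li]c1cc(OC)c(OC)cc1C(O[Si](C)(C)C(C)(C)C)c1ccc(O[Si](C)(C)C(C)(C)C)cc1 | intermediate (not isolated)
7 | 2-[{[tert-butyl(dimethyl)silyl]oxy}(4-{[tert-butyl(dimethyl)silyl]oxy}phenyl)methyl]-4,5-dimethoxybenzaldehyde, racemic | COc1cc(C=O)c(C(O[Si](C)(C)C(C)(C)C)c2ccc(O[Si](C)(C)C(C)(C)C)cc2)cc1OC | intermediate
8 | fumaryl chloride, (E)-but-2-enedioyl dichloride | O=C(Cl)/C=C/C(=O)Cl | starting material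
9 | 1,3-dimethoxybenzene | COc1cccc(OC)c1 | starting material
10 | (E)-1,4-bis(2,4-dimethoxyphenyl)but-2-ene-1,4-dione | COc1ccc(C(=O)/C=C/C(=O)c2ccc(OC)cc2OC)c(OC)c1 | intermediate
11 | 1,4-bis(2,4-dimethoxyphenyl)-2-(tributyl-λ5-phosphanylidene)butane-1,4-dione | CCCCP(CCCC)(CCCC)=C(CC(=O)c1ccc(OC)cc1OC)C(=O)c1ccc(OC)cc1OC | intermediate (not isolated)
12 | (E)-2-{2-[{[tert-butyl(dimethyl)silyl]oxy}(4-{[tert-butyl(dimethyl)silyl]oxy}phenyl)methyl]-4,5-dimethoxybenzylidene}-1,4-bis(2,4-dimethoxyphenyl)butane-1,4-dione, racemic | O=C(C/C(=C\c1cc(OC)c(OC)cc1C(O[Si](C)(C)C(C)(C)C)c1ccc(O[Si](C)(C)C(C)(C)C)cc1)C(=O)c1ccc(OC)cc1OC)c1ccc(OC)cc1OC | intermediate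
13 | (E)-2-{2-[hydroxy(4-hydroxyphenyl)methyl]-4,5-dimethoxybenzylidene}-1,4-bis(2,4-dimethoxyphenyl)butane-1,4-dione, racemic | O=C(C/C(=C\c1cc(OC)c(OC)cc1C(O)c1ccc(O)cc1)C(=O)c1ccc(OC)cc1OC)c1ccc(OC)cc1OC | intermediate
14 | (E)-2-{4,5-dimethoxy-2-[(4-oxocyclohexa-2,5-dien-1-ylidene)methyl]benzylidene}-1,4-bis(2,4-dimethoxyphenyl)butane-1,4-dione | O=C1C=CC(=Cc2cc(OC)c(OC)cc2/C=C(\CC(=O)c2ccc(OC)cc2OC)C(=O)c2ccc(OC)cc2OC)C=C1 | intermediate (not isolated)
15 | [(1R,2R)-1-(4-hydroxyphenyl)-6,7-dimethoxy-1,2-dihydronaphthalene-2,3-diyl]bis[(2,4-dimethoxyphenyl)methanone], cis epimer | O=C(C1=Cc2cc(OC)c(OC)cc2[C@@H](c2ccc(O)cc2)[C@H]1C(=O)c1ccc(OC)cc1OC)c1ccc(OC)cc1OC | intermediate (not isolated)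
16 | [(1R,2S)-1-(4-hydroxyphenyl)-6,7-dimethoxy-1,2-dihydronaphthalene-2,3-diyl]bis[(2,4-dimethoxyphenyl)methanone], trans | O=C(C1=Cc2cc(OC)c(OC)cc2[C@@H](c2ccc(O)cc2)[C@@H]1C(=O)c1ccc(OC)cc1OC)c1ccc(OC)cc1OC | intermediate
17 | [(1R,2S)-6,7-dihydroxy-1-(4-hydroxyphenyl)-1,2-dihydronaphthalene-2,3-diyl]bis[(2,4-dihydroxyphenyl)methanone], trans | O=C(C1=Cc2cc(O)c(O)cc2[C@@H](c2ccc(O)cc2)[C@@H]1C(=O)c1ccc(O)cc1O)c1ccc(O)cc1O | target

**Count and risks**

Total step count: 8. Longest linear sequence: 7 steps (steps 1, 2, 3, 5, 6, 7, 8).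

Steps most likely to fail:

1. Step 7 (new method). The weak chiral acid may enolise the ketone too slowly, so that the quinone methide is trapped intermolecularly through phenol or carbinol oxygen, or ring closure may pass through a loosely bound ion pair with poor facial selectivity. The fallback uses known chemistry, sets out from 13 and comes back at 16. Racemic acid-catalysed dehydrative cyclisation, an established reaction class for benzhydrols and enolisable carbonyl compounds, is run with (PhO)2P(O)OH or TsOH·H2O in CH2Cl2 at rt through the same quinone methide 14. After equilibration at C2 it should give the racemic trans-hexamethyl ether F1. Preparative chromatography on a chiral stationary phase then separates the enantiomers and delivers 16.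

2. Step 5. The α-branched acyl ylide may add only sluggishly to the hindered ortho-substituted aldehyde, leaving the phosphine to reduce or oligomerise the enedione, or the olefination may lose its (E)-selectivity. The fallback replaces olefination by aldol addition and dehydration; it sets out from 9 (and uses 7) and comes back at 12. Friedel–Crafts acylation of two equivalents of 9 with succinyl chloride (AlCl3, CH2Cl2) gives 1,4-bis(2,4-dimethoxyphenyl)butane-1,4-dione F2. Its mono-lithium enolate (LiN(SiMe3)2, THF, −78 °C) adds to 7 to give the aldol adduct F3 as a mixture of diastereomers. Mesylation (MsCl, Et3N, CH2Cl2) to the mesylate F4 and elimination with DBU should give 12, the (E)-isomer being the thermodynamically favoured one.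

3. Step 6. Once freed, the benzhydrol oxygen may add to the neighbouring enone (closure to a phthalan), the fluoride may shift the alkene out of conjugation with the arene, or the carbinol may ionise on silica gel and close without the chiral acid, which would erode the enantiomeric purity reached in step 7. The fallback carries the benzhydryl oxygen as a methyl ether, which needs no unmasking and itself serves as the leaving group; it sets out from 4 and comes back at 16. Acid-catalysed etherification of 4 (MeOH, HC(OMe)3, pyridinium p-toluenesulfonate, rt) gives the benzhydryl methyl ether F5. Bromine–lithium exchange (n-BuLi, THF, −78 °C) to the aryllithium F6 and formylation with DMF give the aldehyde F7. Wittig reaction with ylide 11, generated from 10 and PBu3 as in step 5, gives the benzylidene diketone F8. Bu4NF/AcOH at 0 °C cleaves the aryl silyl ether to give the phenol F9, which has no free carbinol. Under the conditions of step 7, F9 should lose methanol to the same quinone methide 14 and close to 16.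

**Further compounds**

F1 | step 7 | racemic trans-[1-(4-hydroxyphenyl)-6,7-dimethoxy-1,2-dihydronaphthalene-2,3-diyl]bis[(2,4-dimethoxyphenyl)methanone], 1:1 mixture of 16 and its (1S,2R)-enantiomer | O=C(C1=Cc2cc(OC)c(OC)cc2[C@@H](c2ccc(O)cc2)[C@@H]1C(=O)c1ccc(OC)cc1OC)c1ccc(OC)cc1OC.O=C(C1=Cc2cc(OC)c(OC)cc2[C@H](c2ccc(O)cc2)[C@H]1C(=O)c1ccc(OC)cc1OC)c1ccc(OC)cc1OC
F2 | step 5 | 1,4-bis(2,4-dimethoxyphenyl)butane-1,4-dione | O=C(CCC(=O)c1ccc(OC)cc1OC)c1ccc(OC)cc1OC
F3 | step 5 | 2-{[2-({[tert-butyl(dimethyl)silyl]oxy}(4-{[tert-butyl(dimethyl)silyl]oxy}phenyl)methyl)-4,5-dimethoxyphenyl](hydroxy)methyl}-1,4-bis(2,4-dimethoxyphenyl)butane-1,4-dione, mixture of diastereomers | O=C(CC(C(O)c1cc(OC)c(OC)cc1C(O[Si](C)(C)C(C)(C)C)c1ccc(O[Si](C)(C)C(C)(C)C)cc1)C(=O)c1ccc(OC)cc1OC)c1ccc(OC)cc1OC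
F4 | step 5 | methanesulfonate of F3, mixture of diastereomers | O=C(CC(C(OS(C)(=O)=O)c1cc(OC)c(OC)cc1C(O[Si](C)(C)C(C)(C)C)c1ccc(O[Si](C)(C)C(C)(C)C)cc1)C(=O)c1ccc(OC)cc1OC)c1ccc(OC)cc1OC
F5 | step 6 | {4-[(2-bromo-4,5-dimethoxyphenyl)(methoxy)methyl]phenoxy}(tert-butyl)dimethylsilane, racemic | COc1cc(Br)c(C(OC)c2ccc(O[Si](C)(C)C(C)(C)C)cc2)cc1OC
F6 | step 6 | {2-[(4-{[tert-butyl(dimethyl)silyl]oxy}phenyl)(methoxy)methyl]-4,5-dimethoxyphenyl}lithium, racemic | [Li]c1cc(OC)c(OC)cc1C(OC)c1ccc(O[Si](C)(C)C(C)(C)C)cc1
F7 | step 6 | 2-[(4-{[tert-butyl(dimethyl)silyl]oxy}phenyl)(methoxy)methyl]-4,5-dimethoxybenzaldehyde, racemic | COc1cc(C=O)c(C(OC)c2ccc(O[Si](C)(C)C(C)(C)C)cc2)cc1OC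
F8 | step 6 | (E)-2-{2-[(4-{[tert-butyl(dimethyl)silyl]oxy}phenyl)(methoxy)methyl]-4,5-dimethoxybenzylidene}-1,4-bis(2,4-dimethoxyphenyl)butane-1,4-dione, racemic | O=C(C/C(=C\c1cc(OC)c(OC)cc1C(OC)c1ccc(O[Si](C)(C)C(C)(C)C)cc1)C(=O)c1ccc(OC)cc1OC)c1ccc(OC)cc1OC
F9 | step 6 | (E)-2-{2-[(4-hydroxyphenyl)(methoxy)methyl]-4,5-dimethoxybenzylidene}-1,4-bis(2,4-dimethoxyphenyl)butane-1,4-dione, racemic | O=C(C/C(=C\c1cc(OC)c(OC)cc1C(OC)c1ccc(O)cc1)C(=O)c1ccc(OC)cc1OC)c1ccc(OC)cc1OC
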